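**Plan**

- Cuts: (a) C4a–C5 and C8–C8a of ring B (retro-Diels–Alder; hexahydronaphthalene numbering, carboxyl on C4a), giving ring-A dienoate 21 and triene 14; (b) the central CH–CH single bond of the triene (Suzuki) and its C(CH3)=CH unit back to an alkyne and then a formyl group; (c) C1–C2 and C4–C5 of the cyclohexane (C1 carboxyl-bearing, C4 alkenyl-bearing), giving crotonaldehyde and ethyl 4-oxobutenoate.
- Enabling feature: cyclohexane C1 carries a carboxyl and C4 a carbon that can be a formyl group, and C1 and C4 lie on a local mirror plane of the ring. The ring is therefore two C4 enals joined head to tail: the CH3 of crotonaldehyde to the ester-bearing alkene carbon of the oxobutenoate (C2–C1), and Cα of crotonaldehyde to the formyl carbon of the oxobutenoate (C4–C5). Only the cis/trans relationship is left to fix.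
- Forward order: cyclohexane first (step 1), then saturation, alkyne, (E)-alkenylboronate and triene 14; ring A from (S)-citronellal and methyl vinyl ketone, converted to dienoate 21; ring B last, by the Diels–Alder union that copies the presumed biosynthesis from two bisabolane units; then deprotection.
- Stereochemistry: side-chain centre from (S)-citronellal; C2 from the prolinol catalyst; C4a, C5 and C8a from the Diels–Alder step (suprafacial, ester endo, anti to the C2 side chain); both (E)-alkenes from syn-methylboration and hydrozirconation with retentive coupling; trans-cyclohexane from ethoxide equilibration α to the ester.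

Key step: step 1

Step 1
Reactants: 1 (2E)-but-2-enal (crotonaldehyde); 2 ethyl (2E)-4-oxobut-2-enoate
Product: 4 ethyl 4-formyl-5-hydroxycyclohex-3-ene-1-carboxylate, via open-chain dial 3 (not isolated)
Conditions: L-proline (30 mol %), DMF, −10 °C, slow addition of 1 to 2 (1.2 equiv)
Reagents that add atoms: none
Why: Proline condenses with 1 to the 1-aminobutadiene (dienamine), whose γ-carbon adds to the ester-bearing alkene carbon of 2 (β to the formyl group, which is the activated acceptor) to give dial 3; the α-carbon of the remaining enal then closes onto the saturated aldehyde in an amine-mediated Morita–Baylis–Hillman-type aldol step, so that C1–C2 and C4–C5 of the future cyclohexane are made in one flask. The closest known reaction type is the proline-catalysed formal [3+3] annulation of two enals (dimerisation of crotonaldehyde to 6-hydroxy-4-methylcyclohex-1-ene-1-carbaldehyde), run here as a cross-annulation. The ring closes in a 6-(enolexo)-exo-trig mode. The two new stereocentres (C1 from the Michael step, C5 from the aldol step) need no control, because C5 is removed in step 2, C1 is equilibrated in step 6, and C1 and C4 of the saturated ring lie on a local mirror plane. The step needs cross- over homo-annulation and the γ-Michael/α-aldol mode over a Mannich-type [4+2] closure: 2 has no γ-hydrogen and can only act as acceptor, it is the stronger electrophile, 1 is kept at low concentration, and low temperature with proline should favour the hydroxy-enal mode.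

Step 2
Reactants: 4 ethyl 4-formyl-5-hydroxycyclohex-3-ene-1-carboxylate
Product: 7 ethyl 4-formylcyclohexane-1-carboxylate, via mesylate 5 (not isolated), via dienal 6 (not isolated)
Conditions: MsCl, Et3N, CH2Cl2, 0 °C; DBU, 0 °C to rt; aqueous wash; then H2 (1 atm), Pd/C, EtOAc, rt
Reagents that add atoms: none
Why: Mesylation and base-induced 1,4-elimination (vinylogous E1cB through the γ-deprotonated enal) remove the hydroxyl, and catalytic hydrogenation over Pd/C should saturate both C=C bonds of dienal 6 (or of its double-bond isomers) while sparing the formyl group; the cis/trans mixture is carried on because the trans relationship is set in step 6.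

Step 3
Reactants: 7 ethyl 4-formylcyclohexane-1-carboxylate
Product: 8 ethyl 4-ethynylcyclohexane-1-carboxylate
Conditions: dimethyl (1-diazo-2-oxopropyl)phosphonate, K2CO3, EtOH, 0 °C to rt
Reagents that add atoms: dimethyl (1-diazo-2-oxopropyl)phosphonate, COP(=O)(OC)C(=[N+]=[N-])C(C)=O
Why: Ohira–Bestmann (Seyferth–Gilbert) homologation converts the aldehyde into the terminal alkyne under carbonate conditions that the ethyl ester tolerates in ethanol; no stereocentre of consequence is set.

Step 4
Reactants: 8 ethyl 4-ethynylcyclohexane-1-carboxylate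
Product: 9 ethyl 4-[(1E)-1-(4,4,5,5-tetramethyl-1,3,2-dioxaborolan-2-yl)prop-1-en-2-yl]cyclohexane-1-carboxylate
Conditions: B2pin2, MeI, NaOtBu, CuCl (10 mol %), Xantphos (10 mol %), THF, rt
Reagents that add atoms: bis(pinacolato)diboron, CC1(C)OB(OC1(C)C)B1OC(C)(C)C(C)(C)O1; iodomethane, CI
Why: Copper-catalysed carboboration (methylboration) of the terminal alkyne: syn-borylcupration puts boron on the terminal carbon and copper on the internal one, and methylation of the alkenylcopper with retention should give the (E)-trisubstituted alkenylboronate.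

Step 5
Reactants: 10 2-methylbut-1-en-3-yne
Product: 12 (1E)-1-iodo-3-methylbuta-1,3-diene, via alkenylzirconocene chloride 11 (not isolated)
Conditions: Cp2Zr(H)Cl, THF, 0 °C to rt; then I2, 0 °C
Reagents that add atoms: iodine, II
Why: Hydrozirconation with the Schwartz reagent adds syn across the alkyne with zirconium at the terminus and leaves the 1,1-disubstituted alkene alone, and iodinolysis with retention gives the (E)-dienyl iodide.

Step 6
Reactants: 9 ethyl 4-[(1E)-1-(4,4,5,5-tetramethyl-1,3,2-dioxaborolan-2-yl)prop-1-en-2-yl]cyclohexane-1-carboxylate; 12 (1E)-1-iodo-3-methylbuta-1,3-diene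
Product: 14 ethyl trans-4-[(2E,4E)-6-methylhepta-2,4,6-trien-2-yl]cyclohexane-1-carboxylate, via cis/trans triene ester 13 (not isolated)
Conditions: Pd(PPh3)4 (5 mol %), NaOEt, EtOH/toluene, 50 °C; then 70 °C until the cis/trans ratio is constant; chromatography
Reagents that add atoms: none
Why: Suzuki–Miyaura coupling joins the two alkenyl partners with retention of both geometries, and the ethoxide base also epimerises C1 (α to the ester) so that the mixture should drain toward the diequatorial trans isomer (thermodynamic control), the residual cis isomer being separated and returned to the ethoxide.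

Step 7
Reactants: 15 (3S)-3,7-dimethyloct-6-enal ((S)-citronellal); 16 but-3-en-2-one (methyl vinyl ketone)
Product: 18 (4R)-4-[(2S)-6-methylhept-5-en-2-yl]cyclohex-2-en-1-one, via keto aldehyde 17 (not isolated)
Conditions: (R)-α,α-diphenylprolinol trimethylsilyl ether (10 mol %), ethyl 3,4-dihydroxybenzoate (20 mol %), neat, 0 °C; then LiOH, i-PrOH, rt
Reagents that add atoms: none
Why: Enamine-catalysed Michael addition to methyl vinyl ketone followed by intramolecular aldol condensation (Robinson-type annulation); the (R)-prolinol catalyst shields one enamine face and should set the new centre R (catalyst control), while the side-chain centre comes unchanged from (S)-citronellal.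

Step 8
Reactants: 18 (4R)-4-[(2S)-6-methylhept-5-en-2-yl]cyclohex-2-en-1-one
Product: 20 (4R)-4-[(2S)-6-methylhept-5-en-2-yl]cyclohexa-1,5-dien-1-yl trifluoromethanesulfonate, via lithium dienolate 19 (not isolated)
Conditions: LDA, THF, −78 °C; then PhNTf2, −78 to 0 °C
Reagents that add atoms: N-phenylbis(trifluoromethanesulfonimide), FC(F)(F)S(=O)(=O)N(c1ccccc1)S(=O)(=O)C(F)(F)F
Why: Kinetic deprotonation at the α′-CH2 gives the cross-conjugated dienolate, which is O-sulfonylated (enol triflate formation); the γ-stereocentre is not touched at −78 °C.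

Step 9
Reactants: 20 (4R)-4-[(2S)-6-methylhept-5-en-2-yl]cyclohexa-1,5-dien-1-yl trifluoromethanesulfonate
Product: 21 2-(trimethylsilyl)ethyl (4R)-4-[(2S)-6-methylhept-5-en-2-yl]cyclohexa-1,5-diene-1-carboxylate
Conditions: CO (1 atm), Me3SiCH2CH2OH, Et3N, Pd(OAc)2 (5 mol %), PPh3 (10 mol %), DMF, 50 °C
Reagents that add atoms: carbon monoxide, [C-]#[O+]; 2-(trimethylsilyl)ethanol, C[Si](C)(C)CCO
Why: Palladium-catalysed alkoxycarbonylation of the dienyl triflate (oxidative addition, CO insertion, alcoholysis) places the ester on the internal diene carbon without affecting the stereocentres; 21 is used at once because 2-alkoxycarbonyl dienes tend to dimerise.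

Step 10
Reactants: 14 ethyl trans-4-[(2E,4E)-6-methylhepta-2,4,6-trien-2-yl]cyclohexane-1-carboxylate; 21 2-(trimethylsilyl)ethyl (4R)-4-[(2S)-6-methylhept-5-en-2-yl]cyclohexa-1,5-diene-1-carboxylate
Product: 22 2-(trimethylsilyl)ethyl (2R,4aR,5S,8aR)-5-[(1E)-2-[trans-4-(ethoxycarbonyl)cyclohexyl]prop-1-en-1-yl]-7-methyl-2-[(2S)-6-methylhept-5-en-2-yl]-1,2,4a,5,8,8a-hexahydronaphthalene-4a-carboxylate
Conditions: toluene, BHT (cat.), 90 °C, sealed tube, 14 (2 equiv, excess recovered)
Reagents that add atoms: none
Why: Thermal normal-demand Diels–Alder reaction between the terminal 2-methyl-1,3-diene unit of 14 (the inner diene unit cannot reach s-cis) and the ester-activated C1=C2 bond of 21; the diene CH2 terminus should bond to the β-carbon (ortho/para orientation), the cis ring fusion follows from suprafacial addition, C5 from the ester-endo transition state of the (E)-diene, and C4a/C8a from approach anti to the C4 side chain of 21.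

Step 11
Reactants: 22 2-(trimethylsilyl)ethyl (2R,4aR,5S,8aR)-5-[(1E)-2-[trans-4-(ethoxycarbonyl)cyclohexyl]prop-1-en-1-yl]-7-methyl-2-[(2S)-6-methylhept-5-en-2-yl]-1,2,4a,5,8,8a-hexahydronaphthalene-4a-carboxylate
Product: 24 (2R,4aR,5S,8aR)-5-[(1E)-2-(trans-4-carboxycyclohexyl)prop-1-en-1-yl]-7-methyl-2-[(2S)-6-methylhept-5-en-2-yl]-1,2,4a,5,8,8a-hexahydronaphthalene-4a-carboxylic acid, via monoacid 23 (not isolated)
Conditions: TBAF, THF, rt; then LiOH, THF/H2O, 40 °C; aq. HCl to pH 3
Reagents that add atoms: lithium hydroxide, [Li+].[OH-]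
Why: Fluoride attacks silicon and the 2-silylethyl ester fragments (β-elimination), so the hindered quaternary carboxyl is freed without attack at its carbonyl, and the unhindered ethyl ester is then saponified; the alkenes and the thermodynamically preferred trans-cyclohexane are not expected to change.

**Compound list**

1 | (2E)-but-2-enal (crotonaldehyde) | C/C=C/C=O | starting material
2 | ethyl (2E)-4-oxobut-2-enoate | CCOC(=O)/C=C/C=O | starting material
3 | ethyl (4E)-6-oxo-2-(2-oxoethyl)hex-4-enoate (not isolated; C2 configuration immaterial) | CCOC(=O)C(CC=O)C/C=C/C=O | intermediate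
4 | ethyl 4-formyl-5-hydroxycyclohex-3-ene-1-carboxylate (mixture of stereoisomers; C1 and C5 configuration immaterial) | CCOC(=O)C1CC=C(C=O)C(O)C1 | intermediate
5 | ethyl 4-formyl-5-[(methylsulfonyl)oxy]cyclohex-3-ene-1-carboxylate (not isolated) | CCOC(=O)C1CC=C(C=O)C(OS(C)(=O)=O)C1 | intermediate
6 | ethyl 4-formylcyclohexa-2,4-diene-1-carboxylate (not isolated) | CCOC(=O)C1C=CC(C=O)=CC1 | intermediate
7 | ethyl 4-formylcyclohexane-1-carboxylate (cis/trans mixture) | CCOC(=O)C1CCC(C=O)CC1 | intermediate
8 | ethyl 4-ethynylcyclohexane-1-carboxylate (cis/trans mixture) | CCOC(=O)C1CCC(C#C)CC1 | intermediate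
9 | ethyl 4-[(1E)-1-(4,4,5,5-tetramethyl-1,3,2-dioxaborolan-2-yl)prop-1-en-2-yl]cyclohexane-1-carboxylate (cis/trans mixture) | CCOC(=O)C1CCC(CC1)/C(C)=C/B1OC(C)(C)C(C)(C)O1 | intermediate
10 | 2-methylbut-1-en-3-yne | C=C(C)C#C | starting material
11 | chlorobis(cyclopentadienyl)[(1E)-3-methylbuta-1,3-dien-1-yl]zirconium (not isolated; cyclopentadienyl rings drawn σ-bonded) | C=C(C)/C=C/[Zr](Cl)(C1C=CC=C1)C1C=CC=C1 | intermediate
12 | (1E)-1-iodo-3-methylbuta-1,3-diene | C=C(C)/C=C/I | intermediate
13 | ethyl 4-[(2E,4E)-6-methylhepta-2,4,6-trien-2-yl]cyclohexane-1-carboxylate (cis/trans mixture, not isolated) | C=C(C)/C=C/C=C(\C)C1CCC(C(=O)OCC)CC1 | intermediate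
14 | ethyl trans-4-[(2E,4E)-6-methylhepta-2,4,6-trien-2-yl]cyclohexane-1-carboxylate | C=C(C)/C=C/C=C(\C)[C@H]1CC[C@H](C(=O)OCC)CC1 | intermediate
15 | (3S)-3,7-dimethyloct-6-enal ((S)-citronellal) | CC(C)=CCC[C@H](C)CC=O | starting material
16 | but-3-en-2-one (methyl vinyl ketone) | CC(=O)C=C | starting material
17 | (2R)-2-[(2S)-6-methylhept-5-en-2-yl]-5-oxohexanal (not isolated) | CC(C)=CCC[C@H](C)[C@H](C=O)CCC(C)=O | intermediate
18 | (4R)-4-[(2S)-6-methylhept-5-en-2-yl]cyclohex-2-en-1-one | CC(C)=CCC[C@H](C)[C@@H]1C=CC(=O)CC1 | intermediate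
19 | lithium (4R)-4-[(2S)-6-methylhept-5-en-2-yl]cyclohexa-1,5-dien-1-olate (not isolated) | CC(C)=CCC[C@H](C)[C@@H]1C=CC(O[Li])=CC1 | intermediate
20 | (4R)-4-[(2S)-6-methylhept-5-en-2-yl]cyclohexa-1,5-dien-1-yl trifluoromethanesulfonate | CC(C)=CCC[C@H](C)[C@@H]1C=CC(OS(=O)(=O)C(F)(F)F)=CC1 | intermediate
21 | 2-(trimethylsilyl)ethyl (4R)-4-[(2S)-6-methylhept-5-en-2-yl]cyclohexa-1,5-diene-1-carboxylate | CC(C)=CCC[C@H](C)[C@@H]1C=CC(C(=O)OCC[Si](C)(C)C)=CC1 | intermediate
22 | 2-(trimethylsilyl)ethyl (2R,4aR,5S,8aR)-5-[(1E)-2-[trans-4-(ethoxycarbonyl)cyclohexyl]prop-1-en-1-yl]-7-methyl-2-[(2S)-6-methylhept-5-en-2-yl]-1,2,4a,5,8,8a-hexahydronaphthalene-4a-carboxylate | CC(C)=CCC[C@H](C)[C@@H]1C=C[C@]2(C(=O)OCC[Si](C)(C)C)[C@@H](CC(C)=C[C@H]2/C=C(\C)[C@H]2CC[C@H](C(=O)OCC)CC2)C1 | intermediate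
23 | (2R,4aR,5S,8aR)-5-[(1E)-2-[trans-4-(ethoxycarbonyl)cyclohexyl]prop-1-en-1-yl]-7-methyl-2-[(2S)-6-methylhept-5-en-2-yl]-1,2,4a,5,8,8a-hexahydronaphthalene-4a-carboxylic acid (not isolated) | CC(C)=CCC[C@H](C)[C@@H]1C=C[C@]2(C(=O)O)[C@@H](CC(C)=C[C@H]2/C=C(\C)[C@H]2CC[C@H](C(=O)OCC)CC2)C1 | intermediate
24 | (2R,4aR,5S,8aR)-5-[(1E)-2-(trans-4-carboxycyclohexyl)prop-1-en-1-yl]-7-methyl-2-[(2S)-6-methylhept-5-en-2-yl]-1,2,4a,5,8,8a-hexahydronaphthalene-4a-carboxylic acid | CC(C)=CCC[C@H](C)[C@@H]1C=C[C@]2(C(=O)O)[C@@H](CC(C)=C[C@H]2/C=C(\C)[C@H]2CC[C@H](C(=O)O)CC2)C1 | target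

**Totals**

Total step count: 11. Longest linear sequence: 7 steps (1, 2, 3, 4, 6, 10, 11).

**Steps most likely to fail**

Step 10. What may go wrong: 21 is both a locked s-cis diene and a dienophile, so self-dimerisation may compete with the cross-reaction. Incomplete facial selectivity (approach syn to the C4 side chain) and exo approach of the ester would also give diastereomeric adducts that are hard to separate. The fallback changes the activation mode and sets out from 20. Palladium-catalysed reductive carbonylation (Pd(OAc)2, dppp, CO, Et3SiH, DMF) should give (4R)-4-[(2S)-6-methylhept-5-en-2-yl]cyclohexa-1,5-diene-1-carbaldehyde F1. This more reactive α-substituted enal is combined with 14 at low temperature under a triflimide-activated o-tolyl oxazaborolidine (a chiral Lewis acid, catalyst enantiomer matched to the anti preference of the substrate), so that facial and endo selectivity become catalyst-controlled and dimerisation is slowed. The product is (2R,4aR,5S,8aR)-5-[(1E)-2-[trans-4-(ethoxycarbonyl)cyclohexyl]prop-1-en-1-yl]-7-methyl-2-[(2S)-6-methylhept-5-en-2-yl]-1,2,4a,5,8,8a-hexahydronaphthalene-4a-carbaldehyde F2. Pinnick oxidation (NaClO2, NaH2PO4, 2-methylbut-2-ene) of F2 comes back to the route at 23, which is saponified with LiOH as in step 11.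

Step 1. What may go wrong: the annulation may take another course, either a Mannich-type [4+2] closure or α- instead of γ-attack of the dienamine, and 1 may annulate with itself. The fallback gives up 1 and 2 and builds the ring by a cycloaddition. As step 1 opens the route there is no earlier numbered compound to start from, so it sets out from commercial ethyl acrylate and 2-(trimethylsilyloxy)buta-1,3-diene. Their thermal Diels–Alder reaction (para orientation) gives ethyl 4-[(trimethylsilyl)oxy]cyclohex-3-ene-1-carboxylate F3. Mild acid hydrolysis gives ethyl 4-oxocyclohexane-1-carboxylate F4. Wittig reaction with the ylide from (methoxymethyl)triphenylphosphonium chloride and KOtBu gives ethyl 4-(methoxymethylidene)cyclohexane-1-carboxylate F5. Aqueous acid then frees the aldehyde, and the fallback comes back to the route at 7.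

Step 4. What may go wrong: loss of regiocontrol in the borylcupration, protonation of the alkenylcopper before methylation, or base-induced side reactions of the ester. The fallback exchanges the roles of the coupling partners and sets out from 8. Zirconium-catalysed carboalumination (AlMe3, Cp2ZrCl2, CH2Cl2, water-accelerated at low temperature to spare the ester) gives ethyl 4-[(1E)-1-(dimethylalumanyl)prop-1-en-2-yl]cyclohexane-1-carboxylate F6, which is iodinated in the same flask to ethyl 4-[(1E)-1-iodoprop-1-en-2-yl]cyclohexane-1-carboxylate F7. In parallel, 10 is hydroborated with pinacolborane (Cp2Zr(H)Cl as catalyst) to 2-[(1E)-3-methylbuta-1,3-dien-1-yl]-4,4,5,5-tetramethyl-1,3,2-dioxaborolane F8. Suzuki coupling of F7 with F8 under the conditions of step 6 comes back to the route at 13, which is equilibrated to 14 in the same flask.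

**Further compounds**

F1 | step 10 | (4R)-4-[(2S)-6-methylhept-5-en-2-yl]cyclohexa-1,5-diene-1-carbaldehyde | CC(C)=CCC[C@H](C)[C@@H]1C=CC(C=O)=CC1
F2 | step 10 | (2R,4aR,5S,8aR)-5-[(1E)-2-[trans-4-(ethoxycarbonyl)cyclohexyl]prop-1-en-1-yl]-7-methyl-2-[(2S)-6-methylhept-5-en-2-yl]-1,2,4a,5,8,8a-hexahydronaphthalene-4a-carbaldehyde | CC(C)=CCC[C@H](C)[C@@H]1C=C[C@]2(C=O)[C@@H](CC(C)=C[C@H]2/C=C(\C)[C@H]2CC[C@H](C(=O)OCC)CC2)C1
F3 | step 1 | ethyl 4-[(trimethylsilyl)oxy]cyclohex-3-ene-1-carboxylate | CCOC(=O)C1CCC(O[Si](C)(C)C)=CC1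
F4 | step 1 | ethyl 4-oxocyclohexane-1-carboxylate | CCOC(=O)C1CCC(=O)CC1
F5 | step 1 | ethyl 4-(methoxymethylidene)cyclohexane-1-carboxylate | CCOC(=O)C1CCC(=COC)CC1
F6 | step 4 | ethyl 4-[(1E)-1-(dimethylalumanyl)prop-1-en-2-yl]cyclohexane-1-carboxylate | CCOC(=O)C1CCC(CC1)/C(C)=C/[Al](C)C
F7 | step 4 | ethyl 4-[(1E)-1-iodoprop-1-en-2-yl]cyclohexane-1-carboxylate | CCOC(=O)C1CCC(CC1)/C(C)=C/I
F8 | step 4 | 2-[(1E)-3-methylbuta-1,3-dien-1-yl]-4,4,5,5-tetramethyl-1,3,2-dioxaborolane | C=C(C)/C=C/B1OC(C)(C)C(C)(C)O1
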